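In the ten-membered ring the C1 ketone and the butenolide β-carbon C7 are 1,5-related through C8–C9–C10. Joining C1 and C7 as a double bond turns the macrocycle into a cyclopentene (C7–C8–C9–C10–C1) fused to a cycloheptene (C1–C2–C3–C4–C5–C6–C7), a compact bicycle on which C3, C6, C8 and the cis-4,5-epoxide can be set reliably. Ozonolysis of this tetrasubstituted ring-fusion alkene then unveils the cyclodecane-1,7-dione in one operation, without any macrocyclisation. Its substrate is a bicyclo[5.3.0]dec-1(7)-ene bearing the epoxide, protected C3 and C8 oxygens, and O6 already acylated by the phosphonoacetate that afterwards closes the butenolide onto the new C7 ketone.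

Key step: step 19

Remark: carbon labels C1–C15 follow the germacranolide numbering of the target (C11, C12, C13 = lactone α-carbon, carbonyl and CH2O; C14 on C10; C15 on C4) and are used for every intermediate; TBS = tert-butyldimethylsilyl, PMB = 4-methoxybenzyl; the phosphonate-bearing carbon is carried as a mixture of both configurations until the olefination removes it.

Step 1
Reactants: 1 (R)-3-methylcyclopentanone
Product: 2 (R)-trimethyl[(4-methylcyclopent-1-en-1-yl)oxy]silane
Conditions: LiN(i-Pr)2, Me3SiCl (internal quench), THF, −78 °C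
Reagents that add atoms: chlorotrimethylsilane, C[Si](C)(C)Cl
Why: Kinetic enolisation with the hindered amide base and in-situ silylation should favour deprotonation at C7, the α-methylene remote from the methyl-bearing C10 (regioselective silyl enol ether formation); the stereocentre is untouched, and the minor regioisomer later gives only achiral 3-methylcyclopent-2-enone, which is removed after step 2.

Step 2
Reactants: 2 (R)-trimethyl[(4-methylcyclopent-1-en-1-yl)oxy]silane
Product: 3 (S)-4-methylcyclopent-2-en-1-one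
Conditions: Pd(OAc)2 (10 mol %), O2 (1 atm), DMSO, 25 °C
Reagents that add atoms: none
Why: Saegusa–Ito oxidation: palladation of the enol ether at C7 and β-hydride elimination from C1 give the enone without touching C10.

Step 3
Reactants: 3 (S)-4-methylcyclopent-2-en-1-one; 4 tert-butyl[(1-methoxyethenyl)oxy]dimethylsilane
Product: 5 methyl 2-[(1R,5S)-3-(TBSO)-5-methylcyclopent-2-en-1-yl]acetate
Conditions: TBSOTf (5 mol %), CH2Cl2, −78 °C
Reagents that add atoms: none
Why: Mukaiyama–Michael addition: the ketene acetal attacks C1 anti to the C10 methyl and silyl transfer fixes the enol ether between C7 and C8; the new C1 centre is removed again in step 4.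

Step 4
Reactants: 5 methyl 2-[(1R,5S)-3-(TBSO)-5-methylcyclopent-2-en-1-yl]acetate
Product: 6 methyl 2-[(5S)-5-methyl-3-oxocyclopent-1-en-1-yl]acetate
Conditions: Pd(OAc)2 (20 mol %), O2 (1 atm), DMSO, 60 °C
Reagents that add atoms: none
Why: Saegusa–Ito oxidation of the regiodefined enol ether restores the C1=C7 alkene, now with the C2–C3 acetate arm on C1.

Step 5
Reactants: 6 methyl 2-[(5S)-5-methyl-3-oxocyclopent-1-en-1-yl]acetate
Product: 7 methyl 2-[(5S)-2-iodo-5-methyl-3-oxocyclopent-1-en-1-yl]acetate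
Conditions: I2, pyridine, CH2Cl2, 0 → 25 °C
Reagents that add atoms: iodine, II
Why: Pyridine-mediated α-iodination of the enone (conjugate addition, iodination of the enolate, elimination) places iodine on C7, the only enone α-carbon.

Step 6
Reactants: 7 methyl 2-[(5S)-2-iodo-5-methyl-3-oxocyclopent-1-en-1-yl]acetate
Product: 8 methyl 2-[(3S,5S)-3-hydroxy-2-iodo-5-methylcyclopent-1-en-1-yl]acetate
Conditions: (R)-2-methyl-CBS-oxazaborolidine (20 mol %), catecholborane, toluene, −78 °C
Reagents that add atoms: none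
Why: Corey–Bakshi–Shibata reduction: the iodoalkene side is the large group, so the (R)-catalyst should give the (8S)-alcohol, trans to the C10 methyl, by reagent control over the small bias of the remote methyl group.

Step 7
Reactants: 8 methyl 2-[(3S,5S)-3-hydroxy-2-iodo-5-methylcyclopent-1-en-1-yl]acetate
Product: 9 methyl 2-[(3S,5S)-3-(TBSO)-2-iodo-5-methylcyclopent-1-en-1-yl]acetate
Conditions: TBSCl, imidazole, DMF, 25 °C
Reagents that add atoms: tert-butyldimethylsilyl chloride, CC(C)(C)[Si](C)(C)Cl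
Why: Standard silylation of the secondary allylic alcohol; the bulky ether later shields the lower face of C1=C7 in step 15.

Step 8
Reactants: 9 methyl 2-[(3S,5S)-3-(TBSO)-2-iodo-5-methylcyclopent-1-en-1-yl]acetate
Product: 10 2-[(3S,5S)-3-(TBSO)-2-iodo-5-methylcyclopent-1-en-1-yl]-N-methoxy-N-methylacetamide
Conditions: MeNH(OMe)·HCl, AlMe3, CH2Cl2, 0 → 25 °C
Reagents that add atoms: N,O-dimethylhydroxylamine hydrochloride, CNOC.Cl
Why: Weinreb aminolysis of the methyl ester by the aluminium amide; alkenyl iodide and silyl ether are inert.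

Step 9
Reactants: 10 2-[(3S,5S)-3-(TBSO)-2-iodo-5-methylcyclopent-1-en-1-yl]-N-methoxy-N-methylacetamide; 11 isopropenylmagnesium bromide
Product: 12 1-[(3S,5S)-3-(TBSO)-2-iodo-5-methylcyclopent-1-en-1-yl]-3-methylbut-3-en-2-one
Conditions: THF, 0 °C; NH4Cl (aq)
Reagents that add atoms: none
Why: Weinreb ketone synthesis: the chelated tetrahedral adduct prevents over-addition and releases the C3 ketone with C4 and C15 only on work-up.

Step 10
Reactants: 12 1-[(3S,5S)-3-(TBSO)-2-iodo-5-methylcyclopent-1-en-1-yl]-3-methylbut-3-en-2-one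
Product: 13 (2S)-1-[(3S,5S)-3-(TBSO)-2-iodo-5-methylcyclopent-1-en-1-yl]-3-methylbut-3-en-2-ol
Conditions: (R)-2-methyl-CBS-oxazaborolidine (20 mol %), catecholborane, toluene, −78 °C
Reagents that add atoms: none
Why: Corey–Bakshi–Shibata reduction with the isopropenyl group as the large substituent should give the (3S)-allylic alcohol under reagent control; catecholborane at low temperature does not hydroborate the alkene.

Step 11
Reactants: 13 (2S)-1-[(3S,5S)-3-(TBSO)-2-iodo-5-methylcyclopent-1-en-1-yl]-3-methylbut-3-en-2-ol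
Product: 14 tert-butyl{[(1S,4S)-2-iodo-3-[(2S)-2-(PMBO)-3-methylbut-3-en-1-yl]-4-methylcyclopent-2-en-1-yl]oxy}dimethylsilane
Conditions: NaH, PMBCl, n-Bu4NI (cat.), DMF, 0 → 25 °C
Reagents that add atoms: 4-methoxybenzyl chloride, COc1ccc(CCl)cc1
Why: Williamson etherification; the ether cannot direct the later epoxidation and is removed oxidatively at the end, orthogonally to the single silyl ether.

Step 12
Reactants: 14 tert-butyl{[(1S,4S)-2-iodo-3-[(2S)-2-(PMBO)-3-methylbut-3-en-1-yl]-4-methylcyclopent-2-en-1-yl]oxy}dimethylsilane; 15 (2E)-N-methoxy-N-methylbut-2-enamide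
Product: 17 (2E)-1-[(3S,5S)-5-(TBSO)-2-[(2S)-2-(PMBO)-3-methylbut-3-en-1-yl]-3-methylcyclopent-1-en-1-yl]but-2-en-1-one, via vinyllithium 16 (not isolated)
Conditions: t-BuLi (2.1 equiv), Et2O, −78 °C; then 15, −78 → −40 °C; NH4Cl (aq)
Reagents that add atoms: none
Why: Iodine–lithium exchange gives a cyclopentenyllithium that cannot β-eliminate (this would need a cyclic allene), and its 1,2-addition to the Weinreb amide stops at the chelated adduct, so the C6 ketone with the C5 propenyl group is formed without over-addition.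

Step 13
Reactants: 17 (2E)-1-[(3S,5S)-5-(TBSO)-2-[(2S)-2-(PMBO)-3-methylbut-3-en-1-yl]-3-methylcyclopent-1-en-1-yl]but-2-en-1-one
Product: 18 (1R,2E)-1-[(3S,5S)-5-(TBSO)-2-[(2S)-2-(PMBO)-3-methylbut-3-en-1-yl]-3-methylcyclopent-1-en-1-yl]but-2-en-1-ol
Conditions: (S)-2-methyl-CBS-oxazaborolidine (50 mol %), catecholborane, toluene, −78 → −40 °C
Reagents that add atoms: none
Why: Corey–Bakshi–Shibata reduction in which the fully substituted cyclopentenyl group is the large and the propenyl group the small substituent, so the (S)-catalyst should give the (6R)-alcohol, which is the C6 configuration of the target (its descriptor changes later only through substituent priorities).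

Step 14
Reactants: 18 (1R,2E)-1-[(3S,5S)-5-(TBSO)-2-[(2S)-2-(PMBO)-3-methylbut-3-en-1-yl]-3-methylcyclopent-1-en-1-yl]but-2-en-1-ol
Product: 19 (3S,6R,8S,10S)-8-(TBSO)-3-(PMBO)-4,10-dimethylbicyclo[5.3.0]deca-1(7),4-dien-6-ol
Conditions: second-generation Grubbs catalyst (5 mol %), toluene, 80 °C
Reagents that add atoms: none
Why: Ring-closing metathesis: the catalyst loads on the propenyl group and closes onto the isopropenyl group with loss of propene, giving the cycloheptene whose C4=C5 bond is necessarily Z, while the tetrasubstituted C1=C7 alkene is inert.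

Step 15
Reactants: 19 (3S,6R,8S,10S)-8-(TBSO)-3-(PMBO)-4,10-dimethylbicyclo[5.3.0]deca-1(7),4-dien-6-ol
Product: 20 (3S,4R,5S,6S,8S,10S)-8-(TBSO)-4,5-epoxy-3-(PMBO)-4,10-dimethylbicyclo[5.3.0]dec-1(7)-en-6-ol
Conditions: VO(acac)2 (5 mol %), t-BuOOH, CH2Cl2, 0 °C
Reagents that add atoms: tert-butyl hydroperoxide, CC(C)(C)OO
Why: Hydroxyl-directed vanadium-catalysed epoxidation: the vanadate ester of the C6 hydroxyl delivers oxygen to its own face of the trisubstituted C4=C5 alkene, opposite to the C3 ether, setting C4 and C5, while the other allylic alkene C1=C7 is tetrasubstituted and blocked on that face by the neighbouring C8 silyl ether.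

Step 16
Reactants: 21 ethyl 2-(diethoxyphosphoryl)prop-2-enoate
Product: 22 ethyl 2-(diethoxyphosphoryl)-3-(PMBO)propanoate
Conditions: PMBOH, NaH (10 mol %), THF, 0 °C
Reagents that add atoms: 4-methoxybenzyl alcohol, COc1ccc(CO)cc1
Why: Base-catalysed oxa-Michael addition of the alcohol to the doubly activated vinylphosphonate.

Step 17
Reactants: 22 ethyl 2-(diethoxyphosphoryl)-3-(PMBO)propanoate
Product: 23 2-(diethoxyphosphoryl)-3-(PMBO)propanoic acid
Conditions: NaOH (1.05 equiv), EtOH/H2O, 0 °C; then HCl (aq) to pH 3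
Reagents that add atoms: sodium hydroxide, [Na+].[OH-]
Why: Saponification of the activated carboxylic ester is much faster than hydrolysis of the phosphonate esters, and the carboxylate formed is no longer prone to β-elimination of the alkoxide.

Step 18
Reactants: 20 (3S,4R,5S,6S,8S,10S)-8-(TBSO)-4,5-epoxy-3-(PMBO)-4,10-dimethylbicyclo[5.3.0]dec-1(7)-en-6-ol; 23 2-(diethoxyphosphoryl)-3-(PMBO)propanoic acid
Product: 24 (3S,4R,5S,6S,8S,10S)-8-(TBSO)-4,5-epoxy-3-(PMBO)-4,10-dimethylbicyclo[5.3.0]dec-1(7)-en-6-yl 2-(diethoxyphosphoryl)-3-(PMBO)propanoate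
Conditions: DCC, DMAP (10 mol %), CH2Cl2, 0 → 25 °C
Reagents that add atoms: none
Why: Steglich esterification of the C6 hydroxyl; acylating before ring cleavage means the ozonolysis never meets a free allylic hydroxyl and no base-sensitive α-ketol has to be acylated afterwards.

Step 19
Reactants: 24 (3S,4R,5S,6S,8S,10S)-8-(TBSO)-4,5-epoxy-3-(PMBO)-4,10-dimethylbicyclo[5.3.0]dec-1(7)-en-6-yl 2-(diethoxyphosphoryl)-3-(PMBO)propanoate
Product: 26 (3S,4R,5S,6R,8S,10S)-8-(TBSO)-4,5-epoxy-3-(PMBO)-4,10-dimethyl-1,7-dioxocyclodecan-6-yl 2-(diethoxyphosphoryl)-3-(PMBO)propanoate, via methoxy hydroperoxide 25 (not isolated)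
Conditions: O3, CH2Cl2/MeOH (4:1), NaHCO3, Sudan Red 7B, −78 °C; then Me2S, −78 → 25 °C
Reagents that add atoms: ozone, [O-][O+]=O
Why: Ozone adds to C1=C7, the only alkene of 24, by 1,3-dipolar cycloaddition; the primary ozonide collapses to the C7 ketone and the C1 carbonyl oxide, which methanol traps as hydroperoxide 25 and Me2S reduces to the C1 ketone. The closest known reaction type is the ozonolytic opening of the ring-fusion alkene of a fused bicycle to a medium-ring diketone. No ring is closed by bond formation: the ten-membered ring C1–C10 appears because the bond shared by the five- and seven-membered rings is cut. No stereocentre is formed, and C3, C4, C5, C6, C8 and C10 are carried through unchanged. The step needs chemoselectivity for the alkene over the two anisyl rings and no epimerisation at C6, C8 or C10: the tetrasubstituted alkene should react far faster than an alkoxybenzene, the dye end point stops the ozone supply in time, and the buffered reductive work-up at low temperature leaves the α-centres alone. Because O6 is already acylated, no free allylic hydroxyl can divert the carbonyl oxide into fragmentation, and 26 is directly the olefination substrate.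

Step 20
Reactants: 26 (3S,4R,5S,6R,8S,10S)-8-(TBSO)-4,5-epoxy-3-(PMBO)-4,10-dimethyl-1,7-dioxocyclodecan-6-yl 2-(diethoxyphosphoryl)-3-(PMBO)propanoate
Product: 27 (3S,4R,5S,6S,8S,10S)-8-(TBSO)-4,5-epoxy-3,13-bis(PMBO)-1-oxogermacr-7(11)-en-12,6-olide
Conditions: LiCl, i-Pr2NEt, MeCN, 0 → 25 °C
Reagents that add atoms: none
Why: Intramolecular Horner–Wadsworth–Emmons olefination under Masamune–Roush conditions: the lithium-chelated phosphonate anion attacks the neighbouring C7 ketone in a 5-exo closure and loses phosphate to give the C7=C11 butenolide, while the weak amine base leaves C6, C8, C10 and the β-alkoxy ketone alone.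

Step 21
Reactants: 27 (3S,4R,5S,6S,8S,10S)-8-(TBSO)-4,5-epoxy-3,13-bis(PMBO)-1-oxogermacr-7(11)-en-12,6-olide
Product: 28 (3S,4R,5S,6S,8S,10S)-4,5-epoxy-8-hydroxy-3,13-bis(PMBO)-1-oxogermacr-7(11)-en-12,6-olide
Conditions: HF·pyridine, pyridine, THF, 0 → 25 °C
Reagents that add atoms: none
Why: Fluoride-mediated cleavage of the only silyl ether under buffered, mildly acidic conditions to which the benzyl-type ethers, epoxide and lactone are stable.

Step 22
Reactants: 29 tert-butyldimethyl(prop-2-yn-1-yloxy)silane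
Product: 31 tert-butyl 4-(TBSO)but-2-ynoate, via lithium acetylide 30 (not isolated)
Conditions: n-BuLi, THF, −78 °C; then Boc2O, −78 → 0 °C
Reagents that add atoms: di-tert-butyl dicarbonate, CC(C)(C)OC(=O)OC(=O)OC(C)(C)C
Why: Deprotonation of the terminal alkyne and C-acylation of the acetylide by the dicarbonate give the ynoate.

Step 23
Reactants: 31 tert-butyl 4-(TBSO)but-2-ynoate
Product: 32 tert-butyl (2Z)-4-(TBSO)-3-methylbut-2-enoate
Conditions: Me2CuLi (from CuI and MeLi), THF, −78 °C; then MeOH, −78 °C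
Reagents that add atoms: lithium dimethylcuprate, [Li+].C[Cu-]C
Why: Syn-carbocupration (conjugate addition) of the ynoate and cold protonation with retention put the new methyl cis to hydrogen, hence the oxymethyl group cis to the ester (Z).

Step 24
Reactants: 32 tert-butyl (2Z)-4-(TBSO)-3-methylbut-2-enoate
Product: 34 tert-butyl (2Z)-4-acetoxy-3-methylbut-2-enoate, via hydroxy ester 33 (not isolated)
Conditions: Et3N·3HF, THF, 25 °C; then Ac2O, Et3N, DMAP (cat.), 0 °C
Reagents that add atoms: acetic anhydride, CC(=O)OC(C)=O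
Why: Fluoride desilylation followed at once by acetylation in the same flask, so that the Z-configured hydroxy ester has no time to lactonise.

Step 25
Reactants: 34 tert-butyl (2Z)-4-acetoxy-3-methylbut-2-enoate
Product: 35 (2Z)-4-acetoxy-3-methylbut-2-enoic acid
Conditions: CF3CO2H, CH2Cl2, 0 → 25 °C
Reagents that add atoms: none
Why: Acidolysis of the tert-butyl ester with loss of isobutene; acetate and Z-alkene are stable to the acid.

Step 26
Reactants: 28 (3S,4R,5S,6S,8S,10S)-4,5-epoxy-8-hydroxy-3,13-bis(PMBO)-1-oxogermacr-7(11)-en-12,6-olide; 35 (2Z)-4-acetoxy-3-methylbut-2-enoic acid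
Product: 36 (3S,4R,5S,6S,8S,10S)-8-[(2Z)-4-acetoxy-3-methylbut-2-enoyloxy]-4,5-epoxy-3,13-bis(PMBO)-1-oxogermacr-7(11)-en-12,6-olide
Conditions: DCC, DMAP (10 mol %), CH2Cl2, 0 °C
Reagents that add atoms: none
Why: Steglich esterification of the allylic C8 hydroxyl; carbodiimide activation at low temperature without a strong base should avoid Z/E isomerisation of the acid and pre-empt translactonisation to the 12,8-olide.

Step 27
Reactants: 36 (3S,4R,5S,6S,8S,10S)-8-[(2Z)-4-acetoxy-3-methylbut-2-enoyloxy]-4,5-epoxy-3,13-bis(PMBO)-1-oxogermacr-7(11)-en-12,6-olide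
Product: 37 (3S,4R,5S,6S,8S,10S)-8-[(2Z)-4-acetoxy-3-methylbut-2-enoyloxy]-4,5-epoxy-3,13-dihydroxy-1-oxogermacr-7(11)-en-12,6-olide
Conditions: DDQ, CH2Cl2/pH 7 phosphate buffer, 0 → 25 °C
Reagents that add atoms: none
Why: Oxidative cleavage of both benzyl-type ethers by DDQ (hydride abstraction, then hydrolysis of the oxocarbenium ion) under buffered conditions that leave the epoxide, the esters and the electron-poor alkenes untouched.

Step 28
Reactants: 37 (3S,4R,5S,6S,8S,10S)-8-[(2Z)-4-acetoxy-3-methylbut-2-enoyloxy]-4,5-epoxy-3,13-dihydroxy-1-oxogermacr-7(11)-en-12,6-olide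
Product: 38 CNP0232076.1, (3S,4R,5S,6S,8S,10S)-13-acetoxy-8-[(2Z)-4-acetoxy-3-methylbut-2-enoyloxy]-4,5-epoxy-3-hydroxy-1-oxogermacr-7(11)-en-12,6-olide
Conditions: Ac2O (1.1 equiv), 2,4,6-collidine, CH2Cl2, −20 → 0 °C
Reagents that add atoms: acetic anhydride, CC(=O)OC(C)=O
Why: Selective acetylation of the primary allylic C13 hydroxyl; the secondary C3 hydroxyl, flanked by the quaternary epoxide carbon C4, should react much more slowly.

Compound list

1 | (R)-3-methylcyclopentanone | C[C@@H]1CCC(=O)C1 | starting material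
2 | (R)-trimethyl[(4-methylcyclopent-1-en-1-yl)oxy]silane | C[C@@H]1CC=C(O[Si](C)(C)C)C1 | intermediate
3 | (S)-4-methylcyclopent-2-en-1-one | C[C@@H]1C=CC(=O)C1 | intermediate
4 | tert-butyl[(1-methoxyethenyl)oxy]dimethylsilane | C=C(OC)O[Si](C)(C)C(C)(C)C | starting material
5 | methyl 2-[(1R,5S)-3-(tert-butyldimethylsilyloxy)-5-methylcyclopent-2-en-1-yl]acetate | C[C@@H]1[C@@H](CC(=O)OC)C=C(O[Si](C)(C)C(C)(C)C)C1 | intermediate
6 | methyl 2-[(5S)-5-methyl-3-oxocyclopent-1-en-1-yl]acetate | C[C@@H]1C(CC(=O)OC)=CC(=O)C1 | intermediate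
7 | methyl 2-[(5S)-2-iodo-5-methyl-3-oxocyclopent-1-en-1-yl]acetate | C[C@@H]1C(CC(=O)OC)=C(I)C(=O)C1 | intermediate
8 | methyl 2-[(3S,5S)-3-hydroxy-2-iodo-5-methylcyclopent-1-en-1-yl]acetate | C[C@@H]1C(CC(=O)OC)=C(I)[C@@H](O)C1 | intermediate
9 | methyl 2-[(3S,5S)-3-(tert-butyldimethylsilyloxy)-2-iodo-5-methylcyclopent-1-en-1-yl]acetate | C[C@@H]1C(CC(=O)OC)=C(I)[C@@H](O[Si](C)(C)C(C)(C)C)C1 | intermediate
10 | 2-[(3S,5S)-3-(tert-butyldimethylsilyloxy)-2-iodo-5-methylcyclopent-1-en-1-yl]-N-methoxy-N-methylacetamide | C[C@@H]1C(CC(=O)N(C)OC)=C(I)[C@@H](O[Si](C)(C)C(C)(C)C)C1 | intermediate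
11 | isopropenylmagnesium bromide | CC(=C)[Mg]Br | starting material
12 | 1-[(3S,5S)-3-(tert-butyldimethylsilyloxy)-2-iodo-5-methylcyclopent-1-en-1-yl]-3-methylbut-3-en-2-one | C[C@@H]1C(CC(=O)C(C)=C)=C(I)[C@@H](O[Si](C)(C)C(C)(C)C)C1 | intermediate
13 | (2S)-1-[(3S,5S)-3-(tert-butyldimethylsilyloxy)-2-iodo-5-methylcyclopent-1-en-1-yl]-3-methylbut-3-en-2-ol | C[C@@H]1C(C[C@H](O)C(C)=C)=C(I)[C@@H](O[Si](C)(C)C(C)(C)C)C1 | intermediate
14 | tert-butyl{[(1S,4S)-2-iodo-3-[(2S)-2-(4-methoxybenzyloxy)-3-methylbut-3-en-1-yl]-4-methylcyclopent-2-en-1-yl]oxy}dimethylsilane | C[C@@H]1C(C[C@H](OCc2ccc(OC)cc2)C(C)=C)=C(I)[C@@H](O[Si](C)(C)C(C)(C)C)C1 | intermediate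
15 | (2E)-N-methoxy-N-methylbut-2-enamide | C/C=C/C(=O)N(C)OC | starting material
16 | vinyllithium: compound 14 with lithium in place of iodine at C7 | C[C@@H]1C(C[C@H](OCc2ccc(OC)cc2)C(C)=C)=C([Li])[C@@H](O[Si](C)(C)C(C)(C)C)C1 | intermediate
17 | (2E)-1-[(3S,5S)-5-(tert-butyldimethylsilyloxy)-2-[(2S)-2-(4-methoxybenzyloxy)-3-methylbut-3-en-1-yl]-3-methylcyclopent-1-en-1-yl]but-2-en-1-one | C[C@@H]1C(C[C@H](OCc2ccc(OC)cc2)C(C)=C)=C(C(=O)/C=C/C)[C@@H](O[Si](C)(C)C(C)(C)C)C1 | intermediate
18 | (1R,2E)-1-[(3S,5S)-5-(tert-butyldimethylsilyloxy)-2-[(2S)-2-(4-methoxybenzyloxy)-3-methylbut-3-en-1-yl]-3-methylcyclopent-1-en-1-yl]but-2-en-1-ol | C[C@@H]1C(C[C@H](OCc2ccc(OC)cc2)C(C)=C)=C([C@H](O)/C=C/C)[C@@H](O[Si](C)(C)C(C)(C)C)C1 | intermediate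
19 | (3S,6R,8S,10S)-8-(tert-butyldimethylsilyloxy)-3-(4-methoxybenzyloxy)-4,10-dimethylbicyclo[5.3.0]deca-1(7),4-dien-6-ol | C1=2[C@@H](O[Si](C)(C)C(C)(C)C)C[C@H](C)C=2C[C@H](OCc3ccc(OC)cc3)C(C)=C[C@H]1O | intermediate
20 | (3S,4R,5S,6S,8S,10S)-8-(tert-butyldimethylsilyloxy)-4,5-epoxy-3-(4-methoxybenzyloxy)-4,10-dimethylbicyclo[5.3.0]dec-1(7)-en-6-ol | C1=2[C@@H](O[Si](C)(C)C(C)(C)C)C[C@H](C)C=2C[C@H](OCc3ccc(OC)cc3)[C@@]4(C)O[C@H]4[C@H]1O | intermediate
21 | ethyl 2-(diethoxyphosphoryl)prop-2-enoate | C=C(C(=O)OCC)P(=O)(OCC)OCC | starting material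
22 | ethyl 2-(diethoxyphosphoryl)-3-(4-methoxybenzyloxy)propanoate (racemic) | CCOC(=O)C(COCc1ccc(OC)cc1)P(=O)(OCC)OCC | intermediate
23 | 2-(diethoxyphosphoryl)-3-(4-methoxybenzyloxy)propanoic acid (racemic) | OC(=O)C(COCc1ccc(OC)cc1)P(=O)(OCC)OCC | intermediate
24 | 6-O-[2-(diethoxyphosphoryl)-3-(4-methoxybenzyloxy)propanoyl] ester of 20 (two epimers at the phosphonate carbon) | C1=2[C@@H](O[Si](C)(C)C(C)(C)C)C[C@H](C)C=2C[C@H](OCc3ccc(OC)cc3)[C@@]4(C)O[C@H]4[C@H]1OC(=O)C(COCc5ccc(OC)cc5)P(=O)(OCC)OCC | intermediate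
25 | C1 methoxy hydroperoxide: (3S,4R,5S,6R,8S,10S)-8-(tert-butyldimethylsilyloxy)-4,5-epoxy-1-hydroperoxy-1-methoxy-3-(4-methoxybenzyloxy)-4,10-dimethyl-7-oxocyclodecan-6-yl 2-(diethoxyphosphoryl)-3-(4-methoxybenzyloxy)propanoate | O=C1[C@@H](O[Si](C)(C)C(C)(C)C)C[C@H](C)C(OC)(OO)C[C@H](OCc2ccc(OC)cc2)[C@@]3(C)O[C@H]3[C@H]1OC(=O)C(COCc4ccc(OC)cc4)P(=O)(OCC)OCC | intermediate
26 | (3S,4R,5S,6R,8S,10S)-8-(tert-butyldimethylsilyloxy)-4,5-epoxy-3-(4-methoxybenzyloxy)-4,10-dimethyl-1,7-dioxocyclodecan-6-yl 2-(diethoxyphosphoryl)-3-(4-methoxybenzyloxy)propanoate | O=C1[C@@H](O[Si](C)(C)C(C)(C)C)C[C@H](C)C(=O)C[C@H](OCc2ccc(OC)cc2)[C@@]3(C)O[C@H]3[C@H]1OC(=O)C(COCc4ccc(OC)cc4)P(=O)(OCC)OCC | intermediate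
27 | (3S,4R,5S,6S,8S,10S)-8-(tert-butyldimethylsilyloxy)-4,5-epoxy-3,13-bis(4-methoxybenzyloxy)-1-oxogermacr-7(11)-en-12,6-olide | COc1ccc(COCC2=C3[C@@H](O[Si](C)(C)C(C)(C)C)C[C@H](C)C(=O)C[C@H](OCc4ccc(OC)cc4)[C@@]5(C)O[C@H]5[C@H]3OC2=O)cc1 | intermediate
28 | (3S,4R,5S,6S,8S,10S)-4,5-epoxy-8-hydroxy-3,13-bis(4-methoxybenzyloxy)-1-oxogermacr-7(11)-en-12,6-olide | COc1ccc(COCC2=C3[C@@H](O)C[C@H](C)C(=O)C[C@H](OCc4ccc(OC)cc4)[C@@]5(C)O[C@H]5[C@H]3OC2=O)cc1 | intermediate
29 | tert-butyldimethyl(prop-2-yn-1-yloxy)silane | C#CCO[Si](C)(C)C(C)(C)C | starting material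
30 | lithium acetylide of 29 | [Li]C#CCO[Si](C)(C)C(C)(C)C | intermediate
31 | tert-butyl 4-(tert-butyldimethylsilyloxy)but-2-ynoate | CC(C)(C)OC(=O)C#CCO[Si](C)(C)C(C)(C)C | intermediate
32 | tert-butyl (2Z)-4-(tert-butyldimethylsilyloxy)-3-methylbut-2-enoate | CC(C)(C)OC(=O)/C=C(/C)CO[Si](C)(C)C(C)(C)C | intermediate
33 | tert-butyl (2Z)-4-hydroxy-3-methylbut-2-enoate | CC(C)(C)OC(=O)/C=C(/C)CO | intermediate
34 | tert-butyl (2Z)-4-acetoxy-3-methylbut-2-enoate | CC(C)(C)OC(=O)/C=C(/C)COC(C)=O | intermediate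
35 | (2Z)-4-acetoxy-3-methylbut-2-enoic acid | OC(=O)/C=C(/C)COC(C)=O | intermediate
36 | (3S,4R,5S,6S,8S,10S)-8-[(2Z)-4-acetoxy-3-methylbut-2-enoyloxy]-4,5-epoxy-3,13-bis(4-methoxybenzyloxy)-1-oxogermacr-7(11)-en-12,6-olide | COc1ccc(COCC2=C3[C@@H](OC(=O)/C=C(/C)COC(C)=O)C[C@H](C)C(=O)C[C@H](OCc4ccc(OC)cc4)[C@@]5(C)O[C@H]5[C@H]3OC2=O)cc1 | intermediate
37 | (3S,4R,5S,6S,8S,10S)-8-[(2Z)-4-acetoxy-3-methylbut-2-enoyloxy]-4,5-epoxy-3,13-dihydroxy-1-oxogermacr-7(11)-en-12,6-olide | OCC1=C2[C@@H](OC(=O)/C=C(/C)COC(C)=O)C[C@H](C)C(=O)C[C@H](O)[C@@]3(C)O[C@H]3[C@H]2OC1=O | intermediate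
38 | CNP0232076.1, (3S,4R,5S,6S,8S,10S)-13-acetoxy-8-[(2Z)-4-acetoxy-3-methylbut-2-enoyloxy]-4,5-epoxy-3-hydroxy-1-oxogermacr-7(11)-en-12,6-olide | CC(=O)OCC1=C2[C@@H](OC(=O)/C=C(/C)COC(C)=O)C[C@H](C)C(=O)C[C@H](O)[C@@]3(C)O[C@H]3[C@H]2OC1=O | target

Total step count: 28 (22 in the main line, 2 for phosphono acid 23, 4 for side-chain acid 35).
Longest linear sequence: 22 steps (steps 1–15, 18–21 and 26–28).

Steps most likely to fail

Step 19 (key step). Ozone may also attack the electron-rich anisyl rings, the hindered and inductively deactivated alkene may react incompletely, or the peroxidic intermediate may resist reduction. The fallback sets out from 24 and replaces ozone by a two-stage glycol cleavage. Stoichiometric OsO4 with pyridine in CH2Cl2, followed by NaHSO3 work-up, should dihydroxylate C1=C7 (arenes are inert) to the cis-1,7-diol F1; the face of attack is irrelevant because both carbinol carbons become carbonyls. Pb(OAc)4 in CH2Cl2 at 0 °C then cleaves the ditertiary glycol, and the route is rejoined at 26.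

Step 13. Facial selectivity may be poor, or the hindered cross-conjugated ketone may react so slowly that uncatalysed hydride transfer erodes it. The fallback sets out from 17 and moves the reduction onto the ring. Ring-closing metathesis (second-generation Grubbs catalyst, toluene, 80 °C) gives the bicyclic dienone F2, which is used at once because acid or base could expel the C3 ether towards a tropone. Luche reduction (NaBH4, CeCl3·7H2O, MeOH, −78 °C) then relies on substrate control: hydride should approach C6 from the face opposite the C8 silyl ether, placing the hydroxyl cis to it. The route is rejoined at 19.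

Step 15. Oxygen may be transferred to the other allylic alkene, C1=C7, or the bis-allylic alcohol may be oxidised to the ketone. The fallback sets out from 19 and uses nucleophilic instead of directed electrophilic epoxidation. MnO2 in CH2Cl2 gives the bicyclic dienone F2. Hydroperoxide (H2O2, NaOH, MeOH, −20 °C) should add only to C4, the less hindered enone β-carbon, anti to the C3 ether, giving the epoxy ketone F3. Luche reduction (NaBH4, CeCl3·7H2O, MeOH, −78 °C), with hydride anti to both the epoxide oxygen and the C8 silyl ether, returns the cis-epoxy alcohol, and the route is rejoined at 20.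

Further compounds

F1 | step 19 | (3S,4R,5S,6R,8S,10S)-8-(tert-butyldimethylsilyloxy)-4,5-epoxy-1,7-dihydroxy-3-(4-methoxybenzyloxy)-4,10-dimethylbicyclo[5.3.0]decan-6-yl 2-(diethoxyphosphoryl)-3-(4-methoxybenzyloxy)propanoate (cis-1,7-diol, either face) | OC12[C@@H](O[Si](C)(C)C(C)(C)C)C[C@H](C)C2(O)C[C@H](OCc3ccc(OC)cc3)[C@@]4(C)O[C@H]4[C@H]1OC(=O)C(COCc5ccc(OC)cc5)P(=O)(OCC)OCC
F2 | step 13 | (3S,8S,10S)-8-(tert-butyldimethylsilyloxy)-3-(4-methoxybenzyloxy)-4,10-dimethylbicyclo[5.3.0]deca-1(7),4-dien-6-one | C1=2[C@@H](O[Si](C)(C)C(C)(C)C)C[C@H](C)C=2C[C@H](OCc3ccc(OC)cc3)C(C)=CC1=O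
F3 | step 15 | (3S,4R,5R,8S,10S)-8-(tert-butyldimethylsilyloxy)-4,5-epoxy-3-(4-methoxybenzyloxy)-4,10-dimethylbicyclo[5.3.0]dec-1(7)-en-6-one | C1=2[C@@H](O[Si](C)(C)C(C)(C)C)C[C@H](C)C=2C[C@H](OCc3ccc(OC)cc3)[C@@]4(C)O[C@H]4C1=O
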